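**Plan**
- Cut 1: both bonds at the lactone carbonyl carbon are cut (ring A C-C(=O) and C(=O)-O-C7 of ring B). CO comes out, leaving a ring A iodide and the ring B 7-OH, and the formyl group is carried as CH2OSi.
- Cut 2: three C-C bonds of ring A are cut [C(OH)-C(CH2OSi), C(OAr)-CH and C(OH)-CH]. This gives 3-methylcyclobutenone and an alkynyl ether of ring B, so the crowded O-ring A bond goes back to an O-C(sp) bond.
- Enabling feature: in ring A the OH-bearing carbon and the carbon bearing the diaryl ether oxygen are meta. The formyl-bearing carbon lies between them, a CH flanks the OH on its other side, and CH3 is para to the formyl carbon. A vinylketene adding to an aryloxyalkyne leaves exactly this pattern.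
- Forward order: ring B is bought and oxygenated (Elbs), the pyranone ring is closed on it (Kabbe), ring A is grown on the C6 oxygen, and the seven-membered lactone is closed last by carbonylation.
- Stereochemistry: the target is achiral. The one sp3 centre formed in the cascade is transient and is lost on aromatisation.

Key step: step 9

Assumption: the bromo enol ether of step 5 is drawn with the aryloxy group trans to the chain, because copper usually prefers the C-Br bond trans to the substituent. The other isomer would give the same alkyne by a slower syn elimination.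

**Step 1**
Reactants: 1 2,4-dihydroxy-6-methylacetophenone
Product: 2 1-[4-(benzyloxy)-2-hydroxy-6-methylphenyl]ethan-1-one
Conditions: BnBr (1.05 equiv), K2CO3, acetone, reflux
Reagents that add atoms: benzyl bromide, BrCc1ccccc1
Why: Williamson etherification, in which the 2-OH is hydrogen-bonded to the acetyl oxygen and is the less acidic and less nucleophilic hydroxyl, so one equivalent of halide should take the 4-OH only.

**Step 2**
Reactants: 2 1-[4-(benzyloxy)-2-hydroxy-6-methylphenyl]ethan-1-one
Product: 4 1-[4-(benzyloxy)-3,6-dihydroxy-2-methylphenyl]ethan-1-one, via aryl potassium sulfate 3 (not isolated)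
Conditions: K2S2O8, aq KOH, pyridine, 0 °C to rt; unreacted 2 recovered at pH 5; then 2 M HCl, 85 °C, Ar
Reagents that add atoms: potassium peroxodisulfate, [K+].[K+].[O-]S(=O)(=O)OOS(=O)(=O)[O-]
Why: Elbs persulfate oxidation, in which the phenolate attacks peroxodisulfate through the carbon para to its oxygen (the free site between OBn and CH3), as in the classical oxidation of 2-hydroxy-4,6-dialkoxyacetophenones, and acid hydrolysis of 3 then frees the new phenol.

**Step 3**
Reactants: 4 1-[4-(benzyloxy)-3,6-dihydroxy-2-methylphenyl]ethan-1-one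
Product: 6 7-(benzyloxy)-6-hydroxy-2,2,5-trimethylchroman-4-one, via enone 5 (not isolated)
Conditions: acetone (10 equiv), pyrrolidine (1.5 equiv), MeOH, 60 °C, Ar
Reagents that add atoms: acetone, CC(C)=O
Why: Kabbe chromanone synthesis, in which amine-mediated aldol condensation of the acetyl group with acetone gives 5 and the hydroxyl ortho to the acyl group closes the pyranone by 6-endo-trig oxa-Michael addition, while the other hydroxyl is meta to the acyl group and cannot reach.

**Step 4**
Reactants: 7 (tert-butyldimethylsilyloxy)acetaldehyde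
Product: 8 tert-butyl[(3,3-dibromoprop-2-en-1-yl)oxy]dimethylsilane
Conditions: CBr4, PPh3, Zn dust, CH2Cl2, rt; then 7, 0 °C to rt
Reagents that add atoms: carbon tetrabromide, BrC(Br)(Br)Br
Why: Ramirez dibromoolefination (first stage of the Corey-Fuchs sequence), run in the zinc variant so that no bromophosphonium species is left to attack the silyl ether.

**Step 5**
Reactants: 6 7-(benzyloxy)-6-hydroxy-2,2,5-trimethylchroman-4-one; 8 tert-butyl[(3,3-dibromoprop-2-en-1-yl)oxy]dimethylsilane
Product: 9 7-(benzyloxy)-6-{[(1Z)-1-bromo-3-(tert-butyldimethylsilyloxy)prop-1-en-1-yl]oxy}-2,2,5-trimethylchroman-4-one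
Conditions: 8 (1.5 equiv), CuI (10 mol %), 2,2'-bipyridine (20 mol %), K3PO4, toluene, 100 °C, Ar
Reagents that add atoms: none
Why: Copper-catalysed Ullmann-type C-O vinylation of a phenol with a 1,1-dibromoalkene, a known entry to alpha-bromo enol ethers, in which the more accessible C-Br bond trans to the chain reacts first and the two ortho substituents of the phenol plus the excess of 8 hold back a second substitution.

**Step 6**
Reactants: 9 7-(benzyloxy)-6-{[(1Z)-1-bromo-3-(tert-butyldimethylsilyloxy)prop-1-en-1-yl]oxy}-2,2,5-trimethylchroman-4-one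
Product: 10 7-(benzyloxy)-6-{[3-(tert-butyldimethylsilyloxy)prop-1-yn-1-yl]oxy}-2,2,5-trimethylchroman-4-one
Conditions: KOtBu (2.2 equiv), THF, -78 to -20 °C; aq NH4Cl quench
Reagents that add atoms: none
Why: E2 dehydrobromination with H and Br anti across the double bond, the known second stage of the dibromoalkene route to aryl ynol ethers; the first equivalent of base holds the ketone as its enolate, and the low temperature is meant to suppress retro-oxa-Michael opening of the pyranone and propargyl-to-allenyl isomerisation.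

**Step 7**
Reactants: 11 propyne; 12 trichloroacetyl chloride
Product: 14 4,4-dichloro-3-methylcyclobut-2-en-1-one, via dichloroketene 13 (not isolated)
Conditions: zinc-copper couple, Et2O-DME, 0 °C to rt, dry-ice condenser
Reagents that add atoms: none
Why: Ketene-alkyne (2+2) cycloaddition of dichloroketene generated by zinc dechlorination, in which the terminal alkyne carbon attacks the ketene carbonyl carbon so that the methyl group ends at C3.

**Step 8**
Reactants: 14 4,4-dichloro-3-methylcyclobut-2-en-1-one
Product: 15 3-methylcyclobut-2-en-1-one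
Conditions: Zn dust, AcOH, TMEDA, EtOH, 0 °C to rt; careful distillation
Reagents that add atoms: none
Why: Zinc-mediated reductive dechlorination of an alpha,alpha-dichloro ketone through its zinc enolate, with amine-buffered acetic acid as the established way to avoid chloride migration and over-reduction of the strained enone.

**Step 9**
Reactants: 10 7-(benzyloxy)-6-{[3-(tert-butyldimethylsilyloxy)prop-1-yn-1-yl]oxy}-2,2,5-trimethylchroman-4-one; 15 3-methylcyclobut-2-en-1-one
Product: 20 7-(benzyloxy)-6-[2-(tert-butyldimethylsilyloxymethyl)-3-hydroxy-5-methylphenoxy]-2,2,5-trimethylchroman-4-one, via vinylketene 16 (not isolated), via vinylcyclobutenone 17 (not isolated), via dienylketene 18 (not isolated), via cyclohexadienone 19 (not isolated)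
Conditions: 15 (2.5 equiv), toluene (0.5 M), sealed tube, 80 °C then 110 °C; then K2CO3, MeOH, rt
Reagents that add atoms: none
Why: Proposed new method: at 80 °C 15 opens in a four-electron electrocyclic reaction to vinylketene 16, the alkyne carbon of 10 remote from oxygen attacks the ketene carbonyl carbon in a (2+2) cycloaddition to give 17, and four-electron opening to dienylketene 18, six-electron closure to dienone 19 and tautomerisation should then give phenol 20 with three new C-C bonds. The closest known reaction type is the Danheiser benzannulation of cyclobutenones with alkoxyalkynes, siloxyalkynes and ynamides; an aryloxyalkyne has not been used, but the ether oxygen of 10 is meta to the ketone-bearing carbon and is twisted out of conjugation with ring B by its two ortho neighbours (CH3, OBn), so its lone pair still polarises the triple bond, and the absence of a beta C-H bond excludes the retro-ene loss that limits alkyl ynol ethers and permits long heating. Ring A is closed by a thermal disrotatory six-electron electrocyclisation of 18 (bond between the ketene carbon and the terminal CH2), the four-membered ring of 17 serving only as a relay. No stereocentre remains in 20, because the single sp3 centre of racemic 17 is lost in the ring opening. The step needs one regiochemical outcome of the (2+2) event, and the ynol ether polarisation (nucleophilic at the carbon bearing CH2OTBS) secures it, placing OH, CH2OTBS and OAr on three adjacent carbons with CH3 para to the CH2OTBS carbon. Excess volatile 15 and high concentration offset the lower nucleophilicity of 10, and the closing K2CO3/MeOH treatment returns any phenol that surplus ketene has acylated.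

**Step 10**
Reactants: 20 7-(benzyloxy)-6-[2-(tert-butyldimethylsilyloxymethyl)-3-hydroxy-5-methylphenoxy]-2,2,5-trimethylchroman-4-one
Product: 21 7-(benzyloxy)-6-[2-(tert-butyldimethylsilyloxymethyl)-3-hydroxy-6-iodo-5-methylphenoxy]-2,2,5-trimethylchroman-4-one
Conditions: NIS (1.0 equiv), MeCN, -20 to 0 °C, dark
Reagents that add atoms: N-iodosuccinimide, O=C1CCC(=O)N1I
Why: Electrophilic aromatic iodination, in which acceptor-free, orcinol-type ring A should outrun ring B (whose oxygens are vinylogous esters of the ketone) and the site para to the free OH (also ortho to OAr and CH3) is electronically preferred, a bias that acetonitrile reinforces by hydrogen bonding to the OH and crowding its ortho site.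

**Step 11**
Reactants: 21 7-(benzyloxy)-6-[2-(tert-butyldimethylsilyloxymethyl)-3-hydroxy-6-iodo-5-methylphenoxy]-2,2,5-trimethylchroman-4-one
Product: 22 7-(benzyloxy)-6-[3-hydroxy-2-(hydroxymethyl)-6-iodo-5-methylphenoxy]-2,2,5-trimethylchroman-4-one
Conditions: HF·pyridine, pyridine, THF, 0 °C
Reagents that add atoms: none
Why: Fluoride-driven cleavage of a primary silyl ether under buffered conditions that leave the aryl iodide, the benzyl ether and the chromanone untouched.

**Step 12**
Reactants: 22 7-(benzyloxy)-6-[3-hydroxy-2-(hydroxymethyl)-6-iodo-5-methylphenoxy]-2,2,5-trimethylchroman-4-one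
Product: 23 2-{[7-(benzyloxy)-2,2,5-trimethyl-4-oxochroman-6-yl]oxy}-6-hydroxy-3-iodo-4-methylbenzaldehyde
Conditions: activated MnO2 (15 equiv), CH2Cl2, rt
Reagents that add atoms: none
Why: Chemoselective MnO2 oxidation of a benzylic alcohol, well known for 2-hydroxybenzyl alcohols, which stops at the aldehyde that is hydrogen-bonded to the neighbouring OH.

**Step 13**
Reactants: 23 2-{[7-(benzyloxy)-2,2,5-trimethyl-4-oxochroman-6-yl]oxy}-6-hydroxy-3-iodo-4-methylbenzaldehyde
Product: 24 6-hydroxy-2-[(7-hydroxy-2,2,5-trimethyl-4-oxochroman-6-yl)oxy]-3-iodo-4-methylbenzaldehyde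
Conditions: BCl3 (4 equiv), pentamethylbenzene (5 equiv), CH2Cl2, -78 °C; then H2O
Reagents that add atoms: none
Why: Lewis-acid debenzylation of an aryl benzyl ether with a non-basic cation scavenger, chosen over hydrogenolysis because it spares the C-I bond and placed after the oxidation so that no acid-labile benzylic C-O bond remains on ring A.

**Step 14**
Reactants: 24 6-hydroxy-2-[(7-hydroxy-2,2,5-trimethyl-4-oxochroman-6-yl)oxy]-3-iodo-4-methylbenzaldehyde
Product: 25 mollicellin A
Conditions: Pd(OAc)2 (10 mol %), Xantphos (12 mol %), Et3N, CO (1 atm), toluene (0.01 M), 80 °C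
Reagents that add atoms: carbon monoxide, [C-]#[O+]
Why: Palladium-catalysed carbonylative lactonisation (intramolecular aryloxycarbonylation of an aryl iodide), in which oxidative addition to zerovalent palladium formed in situ, CO insertion and acyl transfer to the nearby, more acidic 7-OH close the seven-membered ring, while the ring A OH is para to the acyl carbon, cannot reach it and is hydrogen-bonded to the aldehyde, and dilution suppresses intermolecular esterification.

**Compound list**
1 | 2,4-dihydroxy-6-methylacetophenone | CC(=O)c1c(C)cc(O)cc1O | starting material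
2 | 1-[4-(benzyloxy)-2-hydroxy-6-methylphenyl]ethan-1-one | CC(=O)c1c(C)cc(OCc2ccccc2)cc1O | intermediate
3 | potassium 3-acetyl-6-(benzyloxy)-4-hydroxy-2-methylphenyl sulfate (not isolated) | CC(=O)c1c(C)c(OS(=O)(=O)[O-])c(OCc2ccccc2)cc1O.[K+] | intermediate
4 | 1-[4-(benzyloxy)-3,6-dihydroxy-2-methylphenyl]ethan-1-one | CC(=O)c1c(C)c(O)c(OCc2ccccc2)cc1O | intermediate
5 | 1-[4-(benzyloxy)-3,6-dihydroxy-2-methylphenyl]-3-methylbut-2-en-1-one (not isolated) | CC(C)=CC(=O)c1c(C)c(O)c(OCc2ccccc2)cc1O | intermediate
6 | 7-(benzyloxy)-6-hydroxy-2,2,5-trimethylchroman-4-one | Cc1c(O)c(OCc2ccccc2)cc2OC(C)(C)CC(=O)c12 | intermediate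
7 | (tert-butyldimethylsilyloxy)acetaldehyde | CC(C)(C)[Si](C)(C)OCC=O | starting material
8 | tert-butyl[(3,3-dibromoprop-2-en-1-yl)oxy]dimethylsilane | CC(C)(C)[Si](C)(C)OCC=C(Br)Br | intermediate
9 | 7-(benzyloxy)-6-{[(1Z)-1-bromo-3-(tert-butyldimethylsilyloxy)prop-1-en-1-yl]oxy}-2,2,5-trimethylchroman-4-one | CC(C)(C)[Si](C)(C)OC/C=C(\Br)Oc1c(OCc2ccccc2)cc2OC(C)(C)CC(=O)c2c1C | intermediate
10 | 7-(benzyloxy)-6-{[3-(tert-butyldimethylsilyloxy)prop-1-yn-1-yl]oxy}-2,2,5-trimethylchroman-4-one | CC(C)(C)[Si](C)(C)OCC#COc1c(OCc2ccccc2)cc2OC(C)(C)CC(=O)c2c1C | intermediate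
11 | propyne | CC#C | starting material
12 | trichloroacetyl chloride | O=C(Cl)C(Cl)(Cl)Cl | starting material
13 | dichloroketene (not isolated) | O=C=C(Cl)Cl | intermediate
14 | 4,4-dichloro-3-methylcyclobut-2-en-1-one | CC1=CC(=O)C1(Cl)Cl | intermediate
15 | 3-methylcyclobut-2-en-1-one | CC1=CC(=O)C1 | intermediate
16 | 3-methylbuta-1,3-dien-1-one, the vinylketene (not isolated) | C=C(C)C=C=O | intermediate
17 | racemic 3-aryloxy-2-(tert-butyldimethylsilyloxymethyl)-4-(prop-1-en-2-yl)cyclobut-2-en-1-one, aryl = 7-(benzyloxy)-2,2,5-trimethyl-4-oxochroman-6-yl (not isolated) | C=C(C)C1C(=O)C(CO[Si](C)(C)C(C)(C)C)=C1Oc1c(OCc2ccccc2)cc2OC(C)(C)CC(=O)c2c1C | intermediate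
18 | (3E)-3-aryloxy-2-(tert-butyldimethylsilyloxymethyl)-5-methylhexa-1,3,5-trien-1-one, same aryl group, the dienylketene (not isolated) | C=C(C)/C=C(/Oc1c(OCc2ccccc2)cc2OC(C)(C)CC(=O)c2c1C)C(=C=O)CO[Si](C)(C)C(C)(C)C | intermediate
19 | 3-aryloxy-2-(tert-butyldimethylsilyloxymethyl)-5-methylcyclohexa-2,4-dien-1-one, same aryl group (not isolated) | CC1=CC(Oc2c(OCc3ccccc3)cc3OC(C)(C)CC(=O)c3c2C)=C(CO[Si](C)(C)C(C)(C)C)C(=O)C1 | intermediate
20 | 7-(benzyloxy)-6-[2-(tert-butyldimethylsilyloxymethyl)-3-hydroxy-5-methylphenoxy]-2,2,5-trimethylchroman-4-one | Cc1cc(O)c(CO[Si](C)(C)C(C)(C)C)c(Oc2c(OCc3ccccc3)cc3OC(C)(C)CC(=O)c3c2C)c1 | intermediate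
21 | 7-(benzyloxy)-6-[2-(tert-butyldimethylsilyloxymethyl)-3-hydroxy-6-iodo-5-methylphenoxy]-2,2,5-trimethylchroman-4-one | Cc1cc(O)c(CO[Si](C)(C)C(C)(C)C)c(Oc2c(OCc3ccccc3)cc3OC(C)(C)CC(=O)c3c2C)c1I | intermediate
22 | 7-(benzyloxy)-6-[3-hydroxy-2-(hydroxymethyl)-6-iodo-5-methylphenoxy]-2,2,5-trimethylchroman-4-one | Cc1cc(O)c(CO)c(Oc2c(OCc3ccccc3)cc3OC(C)(C)CC(=O)c3c2C)c1I | intermediate
23 | 2-{[7-(benzyloxy)-2,2,5-trimethyl-4-oxochroman-6-yl]oxy}-6-hydroxy-3-iodo-4-methylbenzaldehyde | Cc1cc(O)c(C=O)c(Oc2c(OCc3ccccc3)cc3OC(C)(C)CC(=O)c3c2C)c1I | intermediate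
24 | 6-hydroxy-2-[(7-hydroxy-2,2,5-trimethyl-4-oxochroman-6-yl)oxy]-3-iodo-4-methylbenzaldehyde | Cc1cc(O)c(C=O)c(Oc2c(O)cc3OC(C)(C)CC(=O)c3c2C)c1I | intermediate
25 | mollicellin A | Cc1cc(O)c(C=O)c2c1C(=O)Oc1cc3c(c(C)c1O2)C(=O)CC(C)(C)O3 | target

**Step count**
- Total steps: 14.
- Longest linear sequence: 11 (steps 1, 2, 3, 5, 6, 9, 10, 11, 12, 13, 14).
- Side branches: step 4, and steps 7 and 8.

**Steps most likely to fail**

1. Step 9 (the step that bears the label).
 - Risk: capture of the vinylketene by the less nucleophilic aryloxyalkyne may be too slow, so the ketene is consumed by self-reaction. The relay cyclobutenone may also fail to open at a temperature the ynol ether tolerates.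
 - Fallback: known chemistry, with ring A bought and the ether made by nucleophilic aromatic substitution. It sets out from 6 and comes back at 20.
 - Commercial 2,6-difluoro-4-methylbenzaldehyde is treated with allyl alcohol and NaH (THF, 0 °C) to give 2-(allyloxy)-6-fluoro-4-methylbenzaldehyde F1.
 - The remaining fluoride, activated by the ortho aldehyde, is displaced by the phenolate of 6 (K2CO3, DMF, 110 °C). This gives 2-(allyloxy)-6-{[7-(benzyloxy)-2,2,5-trimethyl-4-oxochroman-6-yl]oxy}-4-methylbenzaldehyde F2.
 - Aldehyde-selective reduction (NaBH4, MeOH-THF, -40 °C) gives 6-[3-(allyloxy)-2-(hydroxymethyl)-5-methylphenoxy]-7-(benzyloxy)-2,2,5-trimethylchroman-4-one F3.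
 - Silylation (TBSCl, imidazole, DMF) gives 6-[3-(allyloxy)-2-(tert-butyldimethylsilyloxymethyl)-5-methylphenoxy]-7-(benzyloxy)-2,2,5-trimethylchroman-4-one F4.
 - Allyl transfer to morpholine with Pd(PPh3)4 (THF, rt) frees the phenol and gives 20.

2. Step 6.
 - Risk: enolisation of the chromanone may be followed by retro-oxa-Michael opening of the pyranone ring, and the base may isomerise the propargylic ether.
 - Fallback: a redox detour that removes the enolisable ketone. It sets out from 9 and comes back at 10.
 - NaBH4 (MeOH, 0 °C to rt) reduces the ketone to racemic 7-(benzyloxy)-6-{[(1Z)-1-bromo-3-(tert-butyldimethylsilyloxy)prop-1-en-1-yl]oxy}-2,2,5-trimethylchroman-4-ol F5.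
 - KOtBu (2.2 equiv, THF), now facing only an innocuous alkoxide, eliminates HBr to give 7-(benzyloxy)-6-{[3-(tert-butyldimethylsilyloxy)prop-1-yn-1-yl]oxy}-2,2,5-trimethylchroman-4-ol F6.
 - Neutral MnO2 (CH2Cl2, rt) re-oxidises the benzylic alcohol to 10.

3. Step 10.
 - Risk: site selectivity between the two free ring A positions may be poor. Attack ortho to the OH can compete because the para site is flanked by the bulky aryloxy group and the methyl group.
 - Fallback: steric shielding replaces the electronic preference. It sets out from 20 and comes back at 22.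
 - TIPSOTf and 2,6-lutidine (CH2Cl2, 0 °C) give 7-(benzyloxy)-6-[2-(tert-butyldimethylsilyloxymethyl)-5-methyl-3-(triisopropylsilyloxy)phenoxy]-2,2,5-trimethylchroman-4-one F7. Its silyl group is pushed by the neighbouring CH2OTBS over the ortho CH.
 - Iodination with I2 and AgO2CCF3 (NaHCO3, CH2Cl2, 0 °C) should then give 7-(benzyloxy)-6-[2-(tert-butyldimethylsilyloxymethyl)-6-iodo-5-methyl-3-(triisopropylsilyloxy)phenoxy]-2,2,5-trimethylchroman-4-one F8.
 - Global desilylation (TBAF, AcOH, THF, 0 °C) gives 22.

**Further compounds**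
F1 | step 9 | 2-(allyloxy)-6-fluoro-4-methylbenzaldehyde | C=CCOc1cc(C)cc(F)c1C=O
F2 | step 9 | 2-(allyloxy)-6-{[7-(benzyloxy)-2,2,5-trimethyl-4-oxochroman-6-yl]oxy}-4-methylbenzaldehyde | C=CCOc1cc(C)cc(Oc2c(OCc3ccccc3)cc3OC(C)(C)CC(=O)c3c2C)c1C=O
F3 | step 9 | 6-[3-(allyloxy)-2-(hydroxymethyl)-5-methylphenoxy]-7-(benzyloxy)-2,2,5-trimethylchroman-4-one | C=CCOc1cc(C)cc(Oc2c(OCc3ccccc3)cc3OC(C)(C)CC(=O)c3c2C)c1CO
F4 | step 9 | 6-[3-(allyloxy)-2-(tert-butyldimethylsilyloxymethyl)-5-methylphenoxy]-7-(benzyloxy)-2,2,5-trimethylchroman-4-one | C=CCOc1cc(C)cc(Oc2c(OCc3ccccc3)cc3OC(C)(C)CC(=O)c3c2C)c1CO[Si](C)(C)C(C)(C)C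
F5 | step 6 | racemic 7-(benzyloxy)-6-{[(1Z)-1-bromo-3-(tert-butyldimethylsilyloxy)prop-1-en-1-yl]oxy}-2,2,5-trimethylchroman-4-ol | CC(C)(C)[Si](C)(C)OC/C=C(\Br)Oc1c(OCc2ccccc2)cc2OC(C)(C)CC(O)c2c1C
F6 | step 6 | racemic 7-(benzyloxy)-6-{[3-(tert-butyldimethylsilyloxy)prop-1-yn-1-yl]oxy}-2,2,5-trimethylchroman-4-ol | CC(C)(C)[Si](C)(C)OCC#COc1c(OCc2ccccc2)cc2OC(C)(C)CC(O)c2c1C
F7 | step 10 | 7-(benzyloxy)-6-[2-(tert-butyldimethylsilyloxymethyl)-5-methyl-3-(triisopropylsilyloxy)phenoxy]-2,2,5-trimethylchroman-4-one | Cc1cc(O[Si](C(C)C)(C(C)C)C(C)C)c(CO[Si](C)(C)C(C)(C)C)c(Oc2c(OCc3ccccc3)cc3OC(C)(C)CC(=O)c3c2C)c1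
F8 | step 10 | 7-(benzyloxy)-6-[2-(tert-butyldimethylsilyloxymethyl)-6-iodo-5-methyl-3-(triisopropylsilyloxy)phenoxy]-2,2,5-trimethylchroman-4-one | Cc1cc(O[Si](C(C)C)(C(C)C)C(C)C)c(CO[Si](C)(C)C(C)(C)C)c(Oc2c(OCc3ccccc3)cc3OC(C)(C)CC(=O)c3c2C)c1I
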